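The route rests on cutting the bridged acetal at its acetal carbon, a formate-level carbon bonded to ring A (at the carbon ortho to OMe and para to the phenolic oxygen), to the benzylic carbinol oxygen and to the isoquinoline C6 oxygen. In one operation trimethyl orthoformate is inserted between these three partners: the phenol–alcohol pair forms a cyclic orthoester (ring C), and its dioxocarbenium ion is captured by the electron-rich ring A (ring B), creating two C–O bonds, one C–C bond and the acetal stereocentre. The precursor is an anti-aldol β-hydroxy ketone with a free isoquinoline 6-hydroxyl, a silyl-protected ring A phenol and the formyl carbon masked as a dithiane.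

Key step: step 17

Remark on labels: ring A is the formyl-bearing benzene ring with positions a1 (OMe), a2 (CHO), a3 (OH), a4 (H), a5 (bears the acetyl-bearing carbon) and a6 (bears the acetal carbon); ring B is the pyran ring closed between a6 and the acetal carbon; ring C is the 1,3-dioxane ring on the isoquinoline, whose atoms keep their usual locants.
Remark on design: the a2 formyl carbon is carried from the start as a 1,3-dithiane, because formylation of the freed phenol after the cyclisation could also go to a4 and a MgCl2/Et3N/formaldehyde medium would enolise the α-aryl ketone; the dithiane also pushes the silyl ether towards a4, the position that must stay unreactive in the key step.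
Assumption: in the magnesium halide-catalysed anti-aldol the aldehyde adds to the chelated Z-enolate on the face anti to the benzyl group, which is why the (R)-configured auxiliary is chosen.

Step 1
Reactants: 1 4-bromo-2,6-dimethoxybenzaldehyde
Product: 2 4-bromo-2-hydroxy-6-methoxybenzaldehyde
Conditions: BCl3 (1.2 equiv), CH2Cl2, −78 to 0 °C; aq. work-up
Reagents that add atoms: none
Why: Chelation-controlled mono-demethylation, in which BCl3 bridges the aldehyde oxygen and one of the two equivalent ortho methoxy groups and cleaves only that ether, so no regiochemical question arises.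

Step 2
Reactants: 2 4-bromo-2-hydroxy-6-methoxybenzaldehyde
Product: 3 5-bromo-2-(1,3-dithian-2-yl)-3-methoxyphenol
Conditions: HS(CH2)3SH (1.2 equiv), BF3·OEt2 (0.3 equiv), CH2Cl2, 0 °C to rt
Reagents that add atoms: propane-1,3-dithiol, SCCCS
Why: Lewis acid-catalysed dithioacetalisation masks the aldehyde as a 1,3-dithiane that is inert to bases, organometallic reagents, protic acid and Me3SiOTf and fixes the future formyl carbon at a2.

Step 3
Reactants: 3 5-bromo-2-(1,3-dithian-2-yl)-3-methoxyphenol
Product: 4 2-{4-bromo-2-methoxy-6-[(triisopropylsilyl)oxy]phenyl}-1,3-dithiane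
Conditions: iPr3SiOTf (1.3 equiv), 2,6-lutidine (2 equiv), CH2Cl2, 0 °C to rt
Reagents that add atoms: triisopropylsilyl trifluoromethanesulfonate, CC(C)[Si](C(C)C)(C(C)C)OS(=O)(=O)C(F)(F)F
Why: O-Silylation of the hindered phenol with the reactive silyl triflate installs the bulky, acid-stable silyl ether that later shields a4.

Step 4
Reactants: 4 2-{4-bromo-2-methoxy-6-[(triisopropylsilyl)oxy]phenyl}-1,3-dithiane
Product: 5 tert-butyl 2-{4-(1,3-dithian-2-yl)-3-methoxy-5-[(triisopropylsilyl)oxy]phenyl}acetate
Conditions: BrZnCH2CO2tBu (1.5 equiv), Pd2(dba)3 (2 mol %), XPhos (8 mol %), THF, 60 °C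
Reagents that add atoms: (2-tert-butoxy-2-oxoethyl)zinc bromide, CC(C)(C)OC(=O)C[Zn]Br
Why: Palladium-catalysed Negishi-type coupling of the unhindered aryl bromide with a Reformatsky reagent (α-arylation of an ester zinc enolate) runs without strong base and should tolerate the silyl ether and the dithiane.

Step 5
Reactants: 5 tert-butyl 2-{4-(1,3-dithian-2-yl)-3-methoxy-5-[(triisopropylsilyl)oxy]phenyl}acetate
Product: 6 2-{4-(1,3-dithian-2-yl)-3-methoxy-5-[(triisopropylsilyl)oxy]phenyl}acetic acid
Conditions: CF3CO2H/CH2Cl2 (1:4), 0 °C to rt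
Reagents that add atoms: none
Why: Acidolysis of the tert-butyl ester with loss of 2-methylpropene frees the acid, the aryl silyl ether and the dithiane being acid-stable and both free ring positions too hindered for tert-butylation.

Step 6
Reactants: 6 2-{4-(1,3-dithian-2-yl)-3-methoxy-5-[(triisopropylsilyl)oxy]phenyl}acetic acid; 7 (R)-4-benzyloxazolidin-2-one
Product: 9 (R)-4-benzyl-3-(arylacetyl)oxazolidin-2-one, via mixed pivalic anhydride 8 (not isolated)
Conditions: tBuCOCl (1.1 equiv), Et3N (2.5 equiv), THF, −20 °C; then LiCl (1.1 equiv), 7, −20 °C to rt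
Reagents that add atoms: none
Why: N-Acylation of the oxazolidinone through the mixed pivalic anhydride under LiCl/Et3N activation attaches the auxiliary without a strong base.

Step 7
Reactants: 10 2-bromo-4,6-dimethoxybenzaldehyde
Product: 11 2-bromo-4,6-dihydroxybenzaldehyde
Conditions: BBr3 (4 equiv), CH2Cl2, −78 °C to rt; aq. work-up
Reagents that add atoms: none
Why: Exhaustive BBr3 ether cleavage gives the resorcinol aldehyde, whose two phenols differ because only the one ortho to the formyl group is hydrogen-bonded.

Step 8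
Reactants: 11 2-bromo-4,6-dihydroxybenzaldehyde
Product: 12 2-bromo-6-hydroxy-4-(methoxymethoxy)benzaldehyde
Conditions: MeOCH2Cl (1.05 equiv), iPr2NEt (1.2 equiv), CH2Cl2, 0 °C
Reagents that add atoms: chloromethyl methyl ether, COCCl
Why: O-Alkylation (Williamson type) goes selectively to the free, more acidic 4-hydroxyl, since the 6-hydroxyl is locked in a hydrogen bond to the aldehyde.

Step 9
Reactants: 12 2-bromo-6-hydroxy-4-(methoxymethoxy)benzaldehyde
Product: 13 2-bromo-6-methoxy-4-(methoxymethoxy)benzaldehyde
Conditions: MeI (1.5 equiv), K2CO3 (2 equiv), DMF, rt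
Reagents that add atoms: iodomethane, CI
Why: O-Methylation of the remaining chelated phenol completes the unambiguous differentiation of the two oxygens that become the isoquinoline 8-OMe and the protected 6-OH.

Step 10
Reactants: 13 2-bromo-6-methoxy-4-(methoxymethoxy)benzaldehyde
Product: 14 (E)-N-tert-butyl-1-[2-bromo-6-methoxy-4-(methoxymethoxy)phenyl]methanimine
Conditions: tBuNH2 (5 equiv), 4 Å molecular sieves, CH2Cl2, rt
Reagents that add atoms: tert-butylamine, CC(C)(C)N
Why: Condensation to the non-enolisable tert-butyl aldimine protects the formyl group against the lithium amide of the next step and provides the nitrogen of the later annulation.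

Step 11
Reactants: 14 (E)-N-tert-butyl-1-[2-bromo-6-methoxy-4-(methoxymethoxy)phenyl]methanimine
Product: 16 4-bromo-3-[(E)-(tert-butylimino)methyl]-2-methoxy-6-(methoxymethoxy)benzaldehyde, via aryllithium 15 (not isolated)
Conditions: LiN(iPr)2 (1.3 equiv), THF, −78 °C; then DMF (3 equiv), −78 to −20 °C; aq. NaHCO3
Reagents that add atoms: N,N-dimethylformamide, CN(C)C=O
Why: Directed ortho-metalation by a lithium amide, which cannot undergo bromine–lithium exchange, removes the ring hydrogen flanked by the OMe and OCH2OMe groups, and formylation of the aryllithium with DMF places the aldehyde at the future isoquinoline C7.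

Step 12
Reactants: 16 4-bromo-3-[(E)-(tert-butylimino)methyl]-2-methoxy-6-(methoxymethoxy)benzaldehyde; 17 propyne
Product: 19 8-methoxy-6-(methoxymethoxy)-3-methylisoquinoline-7-carbaldehyde, via alkynyl aldimine 18 (not isolated)
Conditions: propyne (3 equiv), PdCl2(PPh3)2 (5 mol %), CuI (5 mol %), Et3N, DMF, 60 °C (sealed); then CuI (10 mol %), 100 °C
Reagents that add atoms: none
Why: Sonogashira coupling followed by copper-catalysed 6-endo-dig attack of the imine nitrogen on the alkyne and loss of 2-methylpropene (Larock isoquinoline synthesis) builds the 3-methylisoquinoline, while the second formyl group has no ortho alkyne and stays untouched.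

Step 13
Reactants: 9 (R)-4-benzyl-3-(arylacetyl)oxazolidin-2-one; 19 8-methoxy-6-(methoxymethoxy)-3-methylisoquinoline-7-carbaldehyde
Product: 21 (2S,3R) anti-aldol imide, via trimethylsilyl ether 20 (not isolated)
Conditions: 9 (1.0 equiv), 19 (1.2 equiv), MgCl2 (0.3 equiv), Et3N (2.5 equiv), Me3SiCl (2 equiv), EtOAc, rt; then 1 M HCl/THF, 0 °C
Reagents that add atoms: none
Why: In this magnesium halide-catalysed anti-aldol of an N-acyloxazolidinone (Evans anti-aldol, soft enolisation) the chelated Z-enolate should be attacked on the face anti to the benzyl group through a boat transition state, which sets the (2S,3R) anti pair, while in situ silylation of the aldolate blocks retro-aldol cleavage.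

Step 14
Reactants: 21 (2S,3R) anti-aldol imide
Product: 22 (2S,3R) β-hydroxy Weinreb amide
Conditions: MeNH(OMe)·HCl (5 equiv), AlMe3 (5 equiv), CH2Cl2, −20 to 0 °C; aq. KNaC4H4O6
Reagents that add atoms: N,O-dimethylhydroxylamine hydrochloride, CNOC.Cl
Why: Aluminium amide transamination (Weinreb amide synthesis), directed by the free β-hydroxyl to the exocyclic imide carbonyl, releases the auxiliary without touching either stereocentre.

Step 15
Reactants: 22 (2S,3R) β-hydroxy Weinreb amide
Product: 23 (3S,4R) β-hydroxy methyl ketone with methoxymethyl ether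
Conditions: MeMgBr (4 equiv), THF, −20 to 0 °C; aq. NH4Cl
Reagents that add atoms: methylmagnesium bromide, C[Mg]Br
Why: Grignard addition to the Weinreb amide stops at the chelated tetrahedral intermediate and gives the methyl ketone on work-up, the magnesium alkoxide formed first lowering the acidity of the neighbouring α-aryl C–H.

Step 16
Reactants: 23 (3S,4R) β-hydroxy methyl ketone with methoxymethyl ether
Product: 24 (3S,4R) anti-aldol diol with free isoquinoline 6-hydroxyl
Conditions: ZnBr2 (1.5 equiv), n-PrSH (3 equiv), CH2Cl2, 0 °C, 10 min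
Reagents that add atoms: none
Why: Lewis acid/thiol cleavage of the aryl methoxymethyl ether (acetal exchange onto the thiol) frees the phenol within minutes under mild conditions that should neither enolise nor dehydrate the α-aryl-β-hydroxy ketone and leave the silyl ether and the dithiane in place.

Step 17
Reactants: 24 (3S,4R) anti-aldol diol with free isoquinoline 6-hydroxyl; 25 trimethyl orthoformate
Product: 28 bridged acetal (dithiane at a2; silyl ether at a3), via cyclic orthoester 26 (not isolated), via dioxocarbenium triflate 27 (not isolated)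
Conditions: 25 (5 equiv), pyridinium p-toluenesulfonate (0.2 equiv), CH2Cl2, rt, then evaporation; Me3SiOTf (2.5 equiv), 2,6-di-tert-butyl-4-methylpyridine (1.5 equiv), CH2Cl2, −78 to −20 °C; aq. NaHCO3
Reagents that add atoms: none
Why: Proposed new method: mild acid-catalysed exchange puts the isoquinoline 6-hydroxyl and the benzylic carbinol oxygen on the orthoformate carbon (ring C closes by 6-exo-trig attack of the second hydroxyl on the acyclic dialkoxycarbenium ion), Me3SiOTf then removes the last methoxide as Me3SiOMe, and the cyclic dioxocarbenium ion is attacked by ring A at a6 in a Friedel–Crafts step that closes ring B 6-endo-trig and ends with rearomatisation. The closest known reactions are the oxa-Pictet–Spengler cyclisation of 2-arylethanols with orthoformates and the Friedel–Crafts capture of dialkoxycarbenium ions, whereas the bridging version that makes two C–O bonds and one C–C bond at one carbon has not been shown. The new acetal stereocentre is dictated by the carbinol centre, because the one-atom oxygen bridge can join the two bridgeheads only if the substituent at the ring C carbinol carbon sits pseudo-axial, which leads to the (R) configuration of the target. The step needs attack at a6 (ortho to OMe, para to the silyloxy group) and not at a4, which the triisopropylsilyl ether, pressed against a4 by the neighbouring dithiane, is meant to secure. It also needs the α-aryl ketone stereocentre to survive, for which the hindered pyridine base, the low temperature and the removal of methanol and excess orthoformate before ionisation are chosen.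

Step 18
Reactants: 28 bridged acetal (dithiane at a2; silyl ether at a3)
Product: 29 bridged acetal aldehyde with silyl ether
Conditions: Hg(ClO4)2·3H2O (3 equiv), CaCO3 (6 equiv), THF/H2O (5:1), 0 °C
Reagents that add atoms: water, O
Why: Mercury-assisted hydrolysis of the dithiane under CaCO3 buffering unmasks the a2 aldehyde under non-basic, non-reducing conditions that should leave the ketone, the bridged acetal and the silyl ether alone.

Step 19
Reactants: 29 bridged acetal aldehyde with silyl ether
Product: 30 target CNP0584953.1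
Conditions: HF·pyridine, pyridine, THF, 0 °C
Reagents that add atoms: none
Why: Fluoride-mediated desilylation of the aryl silyl ether ortho to the aldehyde frees the phenol without the basic conditions that could epimerise the α-aryl ketone or open the acetal by β-elimination.

Compound list
1 | 4-bromo-2,6-dimethoxybenzaldehyde | COc1cc(Br)cc(OC)c1C=O | starting material
2 | 4-bromo-2-hydroxy-6-methoxybenzaldehyde | COc1cc(Br)cc(O)c1C=O | intermediate
3 | 5-bromo-2-(1,3-dithian-2-yl)-3-methoxyphenol | COc1cc(Br)cc(O)c1C1SCCCS1 | intermediate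
4 | 2-{4-bromo-2-methoxy-6-[(triisopropylsilyl)oxy]phenyl}-1,3-dithiane | COc1cc(Br)cc(O[Si](C(C)C)(C(C)C)C(C)C)c1C1SCCCS1 | intermediate
5 | tert-butyl 2-{4-(1,3-dithian-2-yl)-3-methoxy-5-[(triisopropylsilyl)oxy]phenyl}acetate | COc1cc(CC(=O)OC(C)(C)C)cc(O[Si](C(C)C)(C(C)C)C(C)C)c1C1SCCCS1 | intermediate
6 | 2-{4-(1,3-dithian-2-yl)-3-methoxy-5-[(triisopropylsilyl)oxy]phenyl}acetic acid | COc1cc(CC(=O)O)cc(O[Si](C(C)C)(C(C)C)C(C)C)c1C1SCCCS1 | intermediate
7 | (R)-4-benzyloxazolidin-2-one | O=C1OC[C@@H](Cc2ccccc2)N1 | starting material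
8 | mixed anhydride of 6 with pivalic acid (not isolated) | COc1cc(CC(=O)OC(=O)C(C)(C)C)cc(O[Si](C(C)C)(C(C)C)C(C)C)c1C1SCCCS1 | intermediate
9 | (R)-4-benzyl-3-(2-{4-(1,3-dithian-2-yl)-3-methoxy-5-[(triisopropylsilyl)oxy]phenyl}acetyl)oxazolidin-2-one | COc1cc(CC(=O)N2[C@H](Cc3ccccc3)COC2=O)cc(O[Si](C(C)C)(C(C)C)C(C)C)c1C1SCCCS1 | intermediate
10 | 2-bromo-4,6-dimethoxybenzaldehyde | COc1cc(Br)c(C=O)c(OC)c1 | starting material
11 | 2-bromo-4,6-dihydroxybenzaldehyde | Oc1cc(Br)c(C=O)c(O)c1 | intermediate
12 | 2-bromo-6-hydroxy-4-(methoxymethoxy)benzaldehyde | COCOc1cc(Br)c(C=O)c(O)c1 | intermediate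
13 | 2-bromo-6-methoxy-4-(methoxymethoxy)benzaldehyde | COCOc1cc(Br)c(C=O)c(OC)c1 | intermediate
14 | (E)-N-tert-butyl-1-[2-bromo-6-methoxy-4-(methoxymethoxy)phenyl]methanimine | COCOc1cc(Br)c(/C=N/C(C)(C)C)c(OC)c1 | intermediate
15 | {4-bromo-3-[(E)-(tert-butylimino)methyl]-2-methoxy-6-(methoxymethoxy)phenyl}lithium (not isolated) | COCOc1cc(Br)c(/C=N/C(C)(C)C)c(OC)c1[Li] | intermediate
16 | 4-bromo-3-[(E)-(tert-butylimino)methyl]-2-methoxy-6-(methoxymethoxy)benzaldehyde | COCOc1cc(Br)c(/C=N/C(C)(C)C)c(OC)c1C=O | intermediate
17 | propyne | CC#C | starting material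
18 | 3-[(E)-(tert-butylimino)methyl]-2-methoxy-6-(methoxymethoxy)-4-(prop-1-yn-1-yl)benzaldehyde (not isolated) | COCOc1cc(C#CC)c(/C=N/C(C)(C)C)c(OC)c1C=O | intermediate
19 | 8-methoxy-6-(methoxymethoxy)-3-methylisoquinoline-7-carbaldehyde | COCOc1cc2cc(C)ncc2c(OC)c1C=O | intermediate
20 | (R)-4-benzyl-3-[(2S,3R)-2-{4-(1,3-dithian-2-yl)-3-methoxy-5-[(triisopropylsilyl)oxy]phenyl}-3-[8-methoxy-6-(methoxymethoxy)-3-methylisoquinolin-7-yl]-3-[(trimethylsilyl)oxy]propanoyl]oxazolidin-2-one (not isolated) | COc1cc(cc(O[Si](C(C)C)(C(C)C)C(C)C)c1C1SCCCS1)[C@H](C(=O)N1[C@H](Cc2ccccc2)COC1=O)[C@@H](O[Si](C)(C)C)c1c(OCOC)cc2cc(C)ncc2c1OC | intermediate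
21 | (R)-4-benzyl-3-[(2S,3R)-2-{4-(1,3-dithian-2-yl)-3-methoxy-5-[(triisopropylsilyl)oxy]phenyl}-3-hydroxy-3-[8-methoxy-6-(methoxymethoxy)-3-methylisoquinolin-7-yl]propanoyl]oxazolidin-2-one | COc1cc(cc(O[Si](C(C)C)(C(C)C)C(C)C)c1C1SCCCS1)[C@H](C(=O)N1[C@H](Cc2ccccc2)COC1=O)[C@@H](O)c1c(OCOC)cc2cc(C)ncc2c1OC | intermediate
22 | (2S,3R)-2-{4-(1,3-dithian-2-yl)-3-methoxy-5-[(triisopropylsilyl)oxy]phenyl}-3-hydroxy-N-methoxy-3-[8-methoxy-6-(methoxymethoxy)-3-methylisoquinolin-7-yl]-N-methylpropanamide | COc1cc(cc(O[Si](C(C)C)(C(C)C)C(C)C)c1C1SCCCS1)[C@H](C(=O)N(C)OC)[C@@H](O)c1c(OCOC)cc2cc(C)ncc2c1OC | intermediate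
23 | (3S,4R)-3-{4-(1,3-dithian-2-yl)-3-methoxy-5-[(triisopropylsilyl)oxy]phenyl}-4-hydroxy-4-[8-methoxy-6-(methoxymethoxy)-3-methylisoquinolin-7-yl]butan-2-one | COc1cc(cc(O[Si](C(C)C)(C(C)C)C(C)C)c1C1SCCCS1)[C@H](C(C)=O)[C@@H](O)c1c(OCOC)cc2cc(C)ncc2c1OC | intermediate
24 | (3S,4R)-3-{4-(1,3-dithian-2-yl)-3-methoxy-5-[(triisopropylsilyl)oxy]phenyl}-4-hydroxy-4-(6-hydroxy-8-methoxy-3-methylisoquinolin-7-yl)butan-2-one | COc1cc(cc(O[Si](C(C)C)(C(C)C)C(C)C)c1C1SCCCS1)[C@H](C(C)=O)[C@@H](O)c1c(O)cc2cc(C)ncc2c1OC | intermediate
25 | trimethyl orthoformate | COC(OC)OC | starting material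
26 | cyclic orthoester of 24: 2-methoxy-1,3-dioxane ring C spanning the isoquinoline 6-oxygen and the carbinol oxygen, (R) at the carbinol carbon, (S) at the acetyl-bearing carbon, both epimers at the orthoester carbon (not isolated) | COc1cc(cc(O[Si](C(C)C)(C(C)C)C(C)C)c1C1SCCCS1)[C@H](C(C)=O)[C@H]1OC(OC)Oc2cc3cc(C)ncc3c(OC)c21 | intermediate
27 | cyclic dioxocarbenium triflate formed from 26 by loss of methoxide, drawn with the isoquinoline nitrogen free (not isolated) | COc1cc(cc(O[Si](C(C)C)(C(C)C)C(C)C)c1C1SCCCS1)[C@H](C(C)=O)[C@H]1O[CH+]Oc2cc3cc(C)ncc3c(OC)c21.[O-]S(=O)(=O)C(F)(F)F | intermediate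
28 | bridged acetal with the target skeleton, 1,3-dithian-2-yl at a2 and triisopropylsilyl ether at a3; acetal carbon (R), carbinol carbon (R), acetyl-bearing carbon (S) | COc1c(C2SCCCS2)c(O[Si](C(C)C)(C(C)C)C(C)C)cc2c1[C@H]1Oc3cc4cc(C)ncc4c(OC)c3[C@H](O1)[C@H]2C(C)=O | intermediate
29 | bridged acetal with formyl group at a2 and triisopropylsilyl ether at a3; acetal carbon (R), carbinol carbon (R), acetyl-bearing carbon (S) | COc1c(C=O)c(O[Si](C(C)C)(C(C)C)C(C)C)cc2c1[C@H]1Oc3cc4cc(C)ncc4c(OC)c3[C@H](O1)[C@H]2C(C)=O | intermediate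
30 | CNP0584953.1; acetal carbon (R), carbinol carbon (R), acetyl-bearing carbon (S) | COc1c(C=O)c(O)cc2c1[C@H]1Oc3cc4cc(C)ncc4c(OC)c3[C@H](O1)[C@H]2C(C)=O | target

Total step count: 19.
Longest linear sequence: 13 steps (from 10 through steps 7–12 and then steps 13–19; the ring A branch from 1, steps 1–6 and then 13–19, is equally long).

Steps most likely to fail

Step 17 (key step). The dioxocarbenium ion may not be captured by ring A: it can instead collapse by cleavage of the benzylic C–O bond of ring C, be attacked at a4, or the Lewis acid may enolise the ketone. The fallback makes the same three bonds in two known stages and sets out from 23, in which the phenol is still protected. The carbinol alone is condensed with trimethyl orthoformate under Me3SiOTf catalysis in an oxa-Pictet–Spengler cyclisation, which closes ring B first and should give the 1-methoxyisochroman F1 as a mixture at the anomeric carbon. Cleavage of the methoxymethyl ether (ZnBr2, n-PrSH) then gives the free phenol F2. Under anhydrous camphorsulfonic acid the phenol displaces the anomeric methoxy group by intramolecular transacetalisation through the ring B oxocarbenium ion, and the route is rejoined at 28.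

Step 13 (anti-aldol). Addition to the hindered, electron-rich aldehyde may be slow, the isoquinoline nitrogen may sequester the magnesium salt, and facial or anti selectivity may erode. The fallback changes the enolate platform and sets out from 6. The acid is coupled (DCC, DMAP) with (S)-4-benzylthiazolidine-2-thione to the N-acylthiazolidinethione F3. Its MgBr2·OEt2-catalysed anti-aldol with 19 (Et3N, Me3SiCl, EtOAc) is expected to reach the same (2S,3R) pair through the non-chelated enolate face and to give the O-trimethylsilyl adduct F4. Mild acid then gives the free anti-aldol adduct F5. The thiazolidinethione is displaced directly by N,O-dimethylhydroxylamine (imidazole, CH2Cl2) without an aluminium reagent, which returns to the route at 22.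

Step 15 (methyl ketone). The Grignard reagent may deprotonate the acidic α-aryl C–H, which would epimerise the benzylic centre or return the amide, and the magnesium aldolate may undergo retro-aldol cleavage. The fallback avoids a basic carbanion and sets out from 21. The imide is opened with LiSEt to the S-ethyl thioester F6. A Fukuyama coupling with MeZnI and PdCl2(PPh3)2 in toluene then gives the ketone and returns to the route at 23.

Further compounds
F1 | step 17 | 1-methoxyisochroman from 23 (ring B closed, methoxymethyl ether retained, both anomers; carbinol carbon R, acetyl-bearing carbon S) | COc1c(C2SCCCS2)c(O[Si](C(C)C)(C(C)C)C(C)C)cc2c1C(OC)O[C@@H](c1c(OCOC)cc3cc(C)ncc3c1OC)[C@H]2C(C)=O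
F2 | step 17 | 1-methoxyisochroman with free isoquinoline 6-hydroxyl (both anomers; carbinol carbon R, acetyl-bearing carbon S) | COc1c(C2SCCCS2)c(O[Si](C(C)C)(C(C)C)C(C)C)cc2c1C(OC)O[C@@H](c1c(O)cc3cc(C)ncc3c1OC)[C@H]2C(C)=O
F3 | step 13 | (S)-4-benzyl-3-(2-{4-(1,3-dithian-2-yl)-3-methoxy-5-[(triisopropylsilyl)oxy]phenyl}acetyl)thiazolidine-2-thione | COc1cc(CC(=O)N2[C@@H](Cc3ccccc3)CSC2=S)cc(O[Si](C(C)C)(C(C)C)C(C)C)c1C1SCCCS1
F4 | step 13 | O-trimethylsilyl (2S,3R) anti-aldol adduct of F3 and 19 | COc1cc(cc(O[Si](C(C)C)(C(C)C)C(C)C)c1C1SCCCS1)[C@H](C(=O)N1[C@@H](Cc2ccccc2)CSC1=S)[C@@H](O[Si](C)(C)C)c1c(OCOC)cc2cc(C)ncc2c1OC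
F5 | step 13 | (2S,3R) anti-aldol adduct of F3 and 19 with free hydroxyl | COc1cc(cc(O[Si](C(C)C)(C(C)C)C(C)C)c1C1SCCCS1)[C@H](C(=O)N1[C@@H](Cc2ccccc2)CSC1=S)[C@@H](O)c1c(OCOC)cc2cc(C)ncc2c1OC
F6 | step 15 | S-ethyl (2S,3R)-2-{4-(1,3-dithian-2-yl)-3-methoxy-5-[(triisopropylsilyl)oxy]phenyl}-3-hydroxy-3-[8-methoxy-6-(methoxymethoxy)-3-methylisoquinolin-7-yl]propanethioate | COc1cc(cc(O[Si](C(C)C)(C(C)C)C(C)C)c1C1SCCCS1)[C@H](C(=O)SCC)[C@@H](O)c1c(OCOC)cc2cc(C)ncc2c1OC
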